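The synthesis rests on cutting the trans-decalin at C1–C10 (ring A) and C8–C9 (ring B), the two bonds that meet the C9–C10 edge next to quaternary C10. One SmI2 operation makes both. The ketyl of a C1 aldehyde adds to C10 of a C10=C9–C11 enoate, and the samarium enolate thus formed at C9 attacks a C8 ketone, setting C1, C10, C9 and C8. The feature exploited is that C1–O is γ to the C11 carboxyl and C8 is β to it. The precursor is an open chain holding only the C4/C5 stereodiad (from an Ireland–Claisen rearrangement), the aldehyde, the E enoate and a silylmethyl ketone that later gives C8=C17.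

Key step: step 13

Numbering remark: labdane locants are used for every intermediate (C11 on C9, C17 on C8, C18 methyl and C19 ester on C4, C20 methyl on C10).
Assumption: the key-step product is drawn with the C8 hydroxyl axial (the chelate-controlled outcome). This centre is erased in the next step, so the other epimer would serve equally.
Stereochemical check: the spatial arrangements at C4 and C5 of the key-step precursor, and at C1, C4, C5, C9 and C10 of its product, are those of the target. R/S labels change along the route only because substituent priorities change.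

Step 1
Reactants: 1 pent-4-yn-1-ol
Product: 2 4-methoxybenzyl pent-4-yn-1-yl ether
Conditions: NaH, PMBCl, Bu4NI (cat.), THF/DMF, 0 °C → rt
Reagents that add atoms: 4-methoxybenzyl chloride, COc1ccc(CCl)cc1
Why: Williamson ether synthesis on the alkoxide; the 4-methoxybenzyl ether is chosen because it can be removed in step 11 by neutral oxidation, the only kind of unmasking that a β-ketosilane tolerates.

Step 2
Reactants: 2 4-methoxybenzyl pent-4-yn-1-yl ether; 3 acetaldehyde
Product: 6 rac-(E)-7-[(4-methoxybenzyl)oxy]-4-methylhept-3-en-2-ol, via (E)-alkenyldimethylalane 4 (not isolated), via lithium alkenyl(butyl)dimethylaluminate 5 (not isolated)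
Conditions: Me3Al, Cp2ZrCl2 (25 mol %), CH2Cl2, 0 °C → rt; evaporate; n-BuLi, hexane/THF, −78 °C; MeCHO, −78 → 0 °C
Reagents that add atoms: trimethylaluminium, C[Al](C)C
Why: Zirconium-catalysed Negishi carboalumination adds methyl (future C18) and aluminium syn across the alkyne and the derived ate complex adds to the aldehyde with retention, so the C3 chain ends trans to the carbinol carbon (E alkene), the carbinol centre still being racemic.

Step 3
Reactants: 6 rac-(E)-7-[(4-methoxybenzyl)oxy]-4-methylhept-3-en-2-ol; 7 hex-5-enoic acid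
Product: 8 (2R,3E)-7-[(4-methoxybenzyl)oxy]-4-methylhept-3-en-2-yl hex-5-enoate
Conditions: immobilised Candida antarctica lipase B, 4 Å MS, hexane, 40 °C, stopped at ca. 45% conversion
Reagents that add atoms: none
Why: Lipase-catalysed kinetic resolution by direct esterification, in which the enzyme accepts the R methyl carbinol (small methyl, large alkenyl residue), so the controlling stereocentre is secured and the rearrangement substrate is assembled in one operation.

Step 4
Reactants: 8 (2R,3E)-7-[(4-methoxybenzyl)oxy]-4-methylhept-3-en-2-yl hex-5-enoate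
Product: 11 (2R,3S,4E)-2-(but-3-en-1-yl)-3-{3-[(4-methoxybenzyl)oxy]propyl}-3-methylhex-4-enoic acid, via (Z)-silyl ketene acetal 9 (not isolated), via trimethylsilyl ester 10 (not isolated)
Conditions: LiN(i-Pr)2, THF/DMPU (4:1), −78 °C; Me3SiCl; → rt, then 50 °C; 1 M HCl
Reagents that add atoms: none
Why: Ireland–Claisen rearrangement, in which deprotonation in the dipolar medium gives the Z silyl ketene acetal that reacts with the E alkene through a chair whose carbinol methyl must be equatorial (axial it would clash with the axial C18 methyl), so the R carbinol centre is transferred to quaternary C4 and to C5 while the new E propenyl group stores C19.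

Step 5
Reactants: 11 (2R,3S,4E)-2-(but-3-en-1-yl)-3-{3-[(4-methoxybenzyl)oxy]propyl}-3-methylhex-4-enoic acid
Product: 12 (3R,4S,5E)-3-(but-3-en-1-yl)-4-{3-[(4-methoxybenzyl)oxy]propyl}-4-methylhept-5-en-2-one
Conditions: MeLi (3 equiv), Et2O, 0 °C; poured into aq. NH4Cl
Reagents that add atoms: methyllithium, [Li]C
Why: Ketone synthesis from a carboxylic acid with an organolithium, in which the dilithio gem-diolate survives until work-up, so C20 is added only once and C5, never enolised, keeps its configuration.

Step 6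
Reactants: 12 (3R,4S,5E)-3-(but-3-en-1-yl)-4-{3-[(4-methoxybenzyl)oxy]propyl}-4-methylhept-5-en-2-one; 13 trimethyl phosphonoacetate
Product: 14 methyl (2E,4S,5S,6E)-4-(but-3-en-1-yl)-5-{3-[(4-methoxybenzyl)oxy]propyl}-3,5-dimethylocta-2,6-dienoate
Conditions: NaH, DME, 0 °C → 80 °C
Reagents that add atoms: none
Why: Horner–Wadsworth–Emmons olefination, run while only an ether and isolated alkenes accompany the ketone, in which the very large C5 residue set against a methyl group steers the reversible addition to the E enoate (C5 trans to C11).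

Step 7
Reactants: 14 methyl (2E,4S,5S,6E)-4-(but-3-en-1-yl)-5-{3-[(4-methoxybenzyl)oxy]propyl}-3,5-dimethylocta-2,6-dienoate
Product: 16 methyl (2E,4S,5R)-5-carboxy-4-(2-carboxyethyl)-8-[(4-methoxybenzyl)oxy]-3,5-dimethyloct-2-enoate, via C8/C19 dialdehyde 15 (not isolated)
Conditions: O3, CH2Cl2, −78 °C (Sudan Red 7B end point); PPh3; then NaClO2, NaH2PO4, 2-methylbut-2-ene, t-BuOH/H2O, rt
Reagents that add atoms: ozone, [O-][O+]=O; sodium chlorite, [Na+].[O-]Cl=O
Why: Chemoselective ozonolysis (the two isolated alkenes react far faster than the electron-poor, crowded enoate and the dye marks the end point) followed in the same flask by Pinnick oxidation turns the propenyl group into the C19 acid and the butenyl terminus into the C8 acid.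

Step 8
Reactants: 16 methyl (2E,4S,5R)-5-carboxy-4-(2-carboxyethyl)-8-[(4-methoxybenzyl)oxy]-3,5-dimethyloct-2-enoate
Product: 18 methyl (2E,4S,5R)-5-carboxy-4-{3-[methoxy(methyl)amino]-3-oxopropyl}-8-[(4-methoxybenzyl)oxy]-3,5-dimethyloct-2-enoate, via C8 acyl imidazolide 17 (not isolated)
Conditions: CDI (1.05 equiv), CH2Cl2, 0 °C → rt; MeNHOMe·HCl, rt
Reagents that add atoms: N,O-dimethylhydroxylamine hydrochloride, CNOC.Cl
Why: Amide coupling through an acyl imidazolide, in which one equivalent of CDI activates the unhindered C8 acid and not the C19 acid on quaternary C4, so the Weinreb amide is formed at C8 only.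

Step 9
Reactants: 18 methyl (2E,4S,5R)-5-carboxy-4-{3-[methoxy(methyl)amino]-3-oxopropyl}-8-[(4-methoxybenzyl)oxy]-3,5-dimethyloct-2-enoate
Product: 19 methyl (2E,4S,5R)-5-(methoxycarbonyl)-4-{3-[methoxy(methyl)amino]-3-oxopropyl}-8-[(4-methoxybenzyl)oxy]-3,5-dimethyloct-2-enoate
Conditions: MeI, K2CO3, DMF, rt
Reagents that add atoms: iodomethane, CI
Why: SN2 alkylation of the carboxylate on oxygen, an esterification whose rate does not depend on the crowding around the C19 carbonyl carbon.

Step 10
Reactants: 19 methyl (2E,4S,5R)-5-(methoxycarbonyl)-4-{3-[methoxy(methyl)amino]-3-oxopropyl}-8-[(4-methoxybenzyl)oxy]-3,5-dimethyloct-2-enoate; 20 (trimethylsilyl)methylmagnesium chloride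
Product: 21 methyl (2E,4S,5R)-5-(methoxycarbonyl)-8-[(4-methoxybenzyl)oxy]-3,5-dimethyl-4-[3-oxo-4-(trimethylsilyl)butyl]oct-2-enoate
Conditions: 20 (2 equiv), THF, 0 °C; cold sat. aq. NH4Cl; short filtration over deactivated silica
Reagents that add atoms: none
Why: Weinreb ketone synthesis, in which the magnesium chelate of the tetrahedral adduct blocks a second addition and the bulky, mildly nucleophilic Grignard reagent leaves the conjugated C11 ester and the neopentyl-type C19 ester untouched at 0 °C.

Step 11
Reactants: 21 methyl (2E,4S,5R)-5-(methoxycarbonyl)-8-[(4-methoxybenzyl)oxy]-3,5-dimethyl-4-[3-oxo-4-(trimethylsilyl)butyl]oct-2-enoate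
Product: 22 methyl (2E,4S,5R)-8-hydroxy-5-(methoxycarbonyl)-3,5-dimethyl-4-[3-oxo-4-(trimethylsilyl)butyl]oct-2-enoate
Conditions: DDQ, CH2Cl2/pH 7 phosphate buffer, 0 °C
Reagents that add atoms: none
Why: Oxidative cleavage of the 4-methoxybenzyl ether by DDQ (hydride abstraction, then hydrolysis of the oxocarbenium ion) works at neutral pH without fluoride, acid or base, so the C–Si bond next to the ketone is kept.

Step 12
Reactants: 22 methyl (2E,4S,5R)-8-hydroxy-5-(methoxycarbonyl)-3,5-dimethyl-4-[3-oxo-4-(trimethylsilyl)butyl]oct-2-enoate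
Product: 23 methyl (2E,4S,5R)-5-(methoxycarbonyl)-3,5-dimethyl-8-oxo-4-[3-oxo-4-(trimethylsilyl)butyl]oct-2-enoate
Conditions: Dess–Martin periodinane, NaHCO3, CH2Cl2, 0 °C → rt; used at once without chromatography
Reagents that add atoms: none
Why: Dess–Martin oxidation of the primary alcohol, buffered so that the acetic acid released cannot protodesilylate the ketone, and run directly after step 11 so that the δ-hydroxy ester has no time to lactonise.

Step 13
Reactants: 23 methyl (2E,4S,5R)-5-(methoxycarbonyl)-3,5-dimethyl-8-oxo-4-[3-oxo-4-(trimethylsilyl)butyl]oct-2-enoate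
Product: 25 trans-decalin diol diester (1S,4R,5S,8R,9S,10R): C1–OH equatorial; C8–OH axial; C8–CH2SiMe3 equatorial; C9–CO2Me equatorial; C4–CO2Me axial, via ring A samarium enolate 24 (not isolated)
Conditions: SmI2 (0.1 M in THF, 3 equiv), no proton source, −78 °C, slow addition of 23 (0.01 M final), → 0 °C; sat. aq. NaHCO3/Na2S2O3
Reagents that add atoms: none
Why: SmI2 transfers one electron to the C1 aldehyde, the ketyl adds to C10 of the enoate, a second electron converts the C9 radical into a trivalent samarium enolate, and this enolate adds to the C8 ketone before any proton reaches it. The closest known reaction type is the SmI2 ketyl–olefin cyclisation of aldehyde-tethered enoates with intramolecular aldol capture of the samarium enolate. Ring A closes 6-exo-trig (C1–C10) through a chair and ring B closes as a 6-(enolexo)-exo-trig aldol (C8–C9) through a second chair. C10 is set by the existing C5 centre, whose C6 chain stays equatorial so that the small C20 methyl goes axial and the enoate arm equatorial (hence the trans fusion), and C1 is set by the ketyl oxygen turning pseudo-equatorial, away from the enoate arm, which puts it cis to C20. C9 and C8 are set in the ring B chair by samarium bridging the enolate oxygen, the ketone oxygen and the nearby C1 alkoxide, which places the ester and the bulky CH2SiMe3 group equatorial and the C8 oxygen axial. The step needs reduction of the aldehyde in preference to the dialkyl ketone and the β,β-disubstituted enoate, which their reduction potentials secure in additive-free THF, and it needs aldol closure to beat enolate protonation, which the absence of a proton source and the six-membered chelate secure.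

Step 14
Reactants: 25 trans-decalin diol diester
Product: 26 8(17)-methylene hydroxy diester (1S,4R,5S,9R,10R)
Conditions: 48% aq. HF, MeCN, 0 °C
Reagents that add atoms: none
Why: Peterson elimination in its acid-promoted form, in which ionisation at tertiary C8 is assisted by the β-silicon effect and loss of the silyl group can place the alkene only between C8 and C17, while the absence of base avoids retro-aldol cleavage of the β-hydroxy ester and epimerisation at C9.

Step 15
Reactants: 26 8(17)-methylene hydroxy diester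
Product: 27 1,11-diol C19 methyl ester (1S,4R,5S,9R,10R)
Conditions: i-Bu2AlH (4.5 equiv), CH2Cl2, −78 → −20 °C; aq. potassium sodium tartrate
Reagents that add atoms: none
Why: Ester reduction with i-Bu2AlH, selective because the C19 ester is axial on quaternary C4 and screened by the syn-axial C20 methyl whereas the C11 ester lies next to the C1 aluminium alkoxide that activates it (any C1–O/C11 lactone formed earlier gives the same diol).

Step 16
Reactants: 27 1,11-diol C19 methyl ester
Product: 29 C11 tert-butyldimethylsilyl ether C1 acetate, via C11 silyl ether C1 alcohol 28 (not isolated)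
Conditions: TBSCl (1.1 equiv), imidazole, DMAP (cat.), CH2Cl2, 0 °C → rt; then Ac2O, Et3N, rt → 35 °C
Reagents that add atoms: tert-butyldimethylsilyl chloride, CC(C)(C)[Si](C)(C)Cl; acetic anhydride, CC(=O)OC(C)=O
Why: Steric differentiation of a diol, in which TBSCl silylates only the primary C11 hydroxyl and DMAP-catalysed acylation then esterifies C1–OH; C11–O is masked first because the equatorial C1 oxygen sits within reach of C11 and would close a tetrahydrofuran as soon as C11 carried a leaving group.

Step 17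
Reactants: 29 C11 tert-butyldimethylsilyl ether C1 acetate
Product: 30 C11 alcohol C1 acetate (1S,4R,5S,9R,10R)
Conditions: HF·pyridine, THF, 0 °C → rt
Reagents that add atoms: none
Why: Fluoride-mediated desilylation in an acidic medium, which removes the primary silyl ether without the base-induced acetyl migration from O1 to O11.

Step 18
Reactants: 30 C11 alcohol C1 acetate
Product: 31 C11 iodide C1 acetate (1S,4R,5S,9R,10R)
Conditions: PPh3, I2, imidazole, CH2Cl2, 0 °C → rt
Reagents that add atoms: iodine, [I][I]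
Why: Appel-type iodination, an SN2 displacement of the alkoxyphosphonium ion by iodide at the primary carbon, now free of any competing internal nucleophile.

Step 19
Reactants: 32 prop-2-yn-1-ol
Product: 34 (E)-3-iodo-2-methylprop-2-en-1-ol, via alkenylalane alkoxide 33 (not isolated)
Conditions: Me3Al (3 equiv), Cp2ZrCl2 (25 mol %), CH2Cl2, 0 °C → rt; I2, THF, −30 °C
Reagents that add atoms: trimethylaluminium, C[Al](C)C; iodine, [I][I]
Why: Negishi carboalumination followed by iodinolysis with retention, in which syn addition places methyl and iodine cis, the E geometry needed for C12=C13.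

Step 20
Reactants: 34 (E)-3-iodo-2-methylprop-2-en-1-ol
Product: 35 (E)-3-iodo-2-methylprop-2-enal
Conditions: MnO2, CH2Cl2, rt
Reagents that add atoms: none
Why: Allylic alcohol oxidation with MnO2, neutral and selective, with no loss of alkene geometry.

Step 21
Reactants: 35 (E)-3-iodo-2-methylprop-2-enal
Product: 36 (E)-1-iodo-2-methylbuta-1,3-diene
Conditions: MePPh3Br, NaN(SiMe3)2, THF, 0 °C; then 35, −78 °C → rt; kept as a cold solution (volatile)
Reagents that add atoms: methyltriphenylphosphonium bromide, C[P+](c1ccccc1)(c1ccccc1)c1ccccc1.[Br-]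
Why: Wittig methylenation of the enal with the non-stabilised ylide builds C14=C15 and leaves the alkenyl iodide untouched.

Step 22
Reactants: 31 C11 iodide C1 acetate; 36 (E)-1-iodo-2-methylbuta-1,3-diene
Product: 38 CNP0235031.1 (1S,4R,5S,9R,10S,12E), via C11 alkylzinc iodide 37 (not isolated)
Conditions: Zn dust (activated with BrCH2CH2Br and Me3SiCl), LiCl, THF, 40 °C; then 36, PdCl2(dppf) (5 mol %), THF, rt
Reagents that add atoms: none
Why: Negishi coupling, in which zinc inserts into the primary C–I bond without harming acetate or ester and the palladium-catalysed coupling with the alkenyl iodide proceeds with retention, which delivers the E C12=C13 bond and completes the side chain.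

Compound list
1 | pent-4-yn-1-ol | C#CCCCO | starting material
2 | 4-methoxybenzyl pent-4-yn-1-yl ether | C#CCCCOCc1ccc(OC)cc1 | intermediate
3 | acetaldehyde | CC=O | starting material
4 | (E)-alkenyldimethylalane (Al cis to methyl) | C[Al](C)/C=C(C)/CCCOCc1ccc(OC)cc1 | intermediate
5 | lithium (E)-alkenyl(butyl)dimethylaluminate | [Li+].CCCC[Al-](C)(C)/C=C(C)/CCCOCc1ccc(OC)cc1 | intermediate
6 | rac-(E)-7-[(4-methoxybenzyl)oxy]-4-methylhept-3-en-2-ol | CC(O)/C=C(C)/CCCOCc1ccc(OC)cc1 | intermediate
7 | hex-5-enoic acid | C=CCCCC(=O)O | starting material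
8 | (2R,3E)-7-[(4-methoxybenzyl)oxy]-4-methylhept-3-en-2-yl hex-5-enoate | C=CCCCC(=O)O[C@H](C)/C=C(C)/CCCOCc1ccc(OC)cc1 | intermediate
9 | (Z)-trimethylsilyl ketene acetal of 8 (C6 chain cis to OSiMe3) | C=CCC/C=C(\O[Si](C)(C)C)O[C@H](C)/C=C(C)/CCCOCc1ccc(OC)cc1 | intermediate
10 | trimethylsilyl (2R,3S,4E)-2-(but-3-en-1-yl)-3-{3-[(4-methoxybenzyl)oxy]propyl}-3-methylhex-4-enoate | COc1ccc(COCCC[C@@](C)(/C=C/C)[C@@H](CCC=C)C(=O)O[Si](C)(C)C)cc1 | intermediate
11 | (2R,3S,4E)-2-(but-3-en-1-yl)-3-{3-[(4-methoxybenzyl)oxy]propyl}-3-methylhex-4-enoic acid | COc1ccc(COCCC[C@@](C)(/C=C/C)[C@@H](CCC=C)C(=O)O)cc1 | intermediate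
12 | (3R,4S,5E)-3-(but-3-en-1-yl)-4-{3-[(4-methoxybenzyl)oxy]propyl}-4-methylhept-5-en-2-one | COc1ccc(COCCC[C@@](C)(/C=C/C)[C@@H](CCC=C)C(C)=O)cc1 | intermediate
13 | trimethyl phosphonoacetate | COC(=O)CP(=O)(OC)OC | starting material
14 | methyl (2E,4S,5S,6E)-4-(but-3-en-1-yl)-5-{3-[(4-methoxybenzyl)oxy]propyl}-3,5-dimethylocta-2,6-dienoate | COc1ccc(COCCC[C@@](C)(/C=C/C)[C@@H](CCC=C)/C(C)=C/C(=O)OC)cc1 | intermediate
15 | methyl (2E,4S,5R)-5-formyl-8-[(4-methoxybenzyl)oxy]-3,5-dimethyl-4-(3-oxopropyl)oct-2-enoate | COc1ccc(COCCC[C@@](C)(C=O)[C@@H](CCC=O)/C(C)=C/C(=O)OC)cc1 | intermediate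
16 | methyl (2E,4S,5R)-5-carboxy-4-(2-carboxyethyl)-8-[(4-methoxybenzyl)oxy]-3,5-dimethyloct-2-enoate | COc1ccc(COCCC[C@@](C)(C(=O)O)[C@@H](CCC(=O)O)/C(C)=C/C(=O)OC)cc1 | intermediate
17 | C8 acyl imidazolide of 16 | COc1ccc(COCCC[C@@](C)(C(=O)O)[C@@H](CCC(=O)n2ccnc2)/C(C)=C/C(=O)OC)cc1 | intermediate
18 | methyl (2E,4S,5R)-5-carboxy-4-{3-[methoxy(methyl)amino]-3-oxopropyl}-8-[(4-methoxybenzyl)oxy]-3,5-dimethyloct-2-enoate | COc1ccc(COCCC[C@@](C)(C(=O)O)[C@@H](CCC(=O)N(C)OC)/C(C)=C/C(=O)OC)cc1 | intermediate
19 | methyl (2E,4S,5R)-5-(methoxycarbonyl)-4-{3-[methoxy(methyl)amino]-3-oxopropyl}-8-[(4-methoxybenzyl)oxy]-3,5-dimethyloct-2-enoate | COc1ccc(COCCC[C@@](C)(C(=O)OC)[C@@H](CCC(=O)N(C)OC)/C(C)=C/C(=O)OC)cc1 | intermediate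
20 | (trimethylsilyl)methylmagnesium chloride | C[Si](C)(C)C[Mg]Cl | starting material
21 | methyl (2E,4S,5R)-5-(methoxycarbonyl)-8-[(4-methoxybenzyl)oxy]-3,5-dimethyl-4-[3-oxo-4-(trimethylsilyl)butyl]oct-2-enoate | COc1ccc(COCCC[C@@](C)(C(=O)OC)[C@@H](CCC(=O)C[Si](C)(C)C)/C(C)=C/C(=O)OC)cc1 | intermediate
22 | methyl (2E,4S,5R)-8-hydroxy-5-(methoxycarbonyl)-3,5-dimethyl-4-[3-oxo-4-(trimethylsilyl)butyl]oct-2-enoate | OCCC[C@@](C)(C(=O)OC)[C@@H](CCC(=O)C[Si](C)(C)C)/C(C)=C/C(=O)OC | intermediate
23 | methyl (2E,4S,5R)-5-(methoxycarbonyl)-3,5-dimethyl-8-oxo-4-[3-oxo-4-(trimethylsilyl)butyl]oct-2-enoate (key-step precursor) | O=CCC[C@@](C)(C(=O)OC)[C@@H](CCC(=O)C[Si](C)(C)C)/C(C)=C/C(=O)OC | intermediate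
24 | ring A bis(diiodosamarium) alkoxide/ester enolate (C1–C10 closed, enolate at C9) | COC(O[Sm](I)I)=C[C@]1(C)[C@@H](O[Sm](I)I)CC[C@@](C)(C(=O)OC)[C@H]1CCC(=O)C[Si](C)(C)C | intermediate
25 | trans-decalin diol diester, labdane locants (1S,4R,5S,8R,9S,10R): 1-OH, 8-OH, 8-CH2SiMe3, 9-CO2Me, 4-CO2Me (key-step product) | COC(=O)[C@@H]1[C@@](O)(C[Si](C)(C)C)CC[C@H]2[C@@]1(C)[C@@H](O)CC[C@@]2(C)C(=O)OC | intermediate
26 | 8(17)-methylene hydroxy diester (1S,4R,5S,9R,10R) | COC(=O)[C@@H]1C(=C)CC[C@H]2[C@@]1(C)[C@@H](O)CC[C@@]2(C)C(=O)OC | intermediate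
27 | 1,11-diol C19 methyl ester (1S,4R,5S,9R,10R) | OC[C@@H]1C(=C)CC[C@H]2[C@@]1(C)[C@@H](O)CC[C@@]2(C)C(=O)OC | intermediate
28 | C11 tert-butyldimethylsilyl ether, C1 alcohol | CC(C)(C)[Si](C)(C)OC[C@@H]1C(=C)CC[C@H]2[C@@]1(C)[C@@H](O)CC[C@@]2(C)C(=O)OC | intermediate
29 | C11 tert-butyldimethylsilyl ether, C1 acetate | CC(C)(C)[Si](C)(C)OC[C@@H]1C(=C)CC[C@H]2[C@@]1(C)[C@@H](OC(C)=O)CC[C@@]2(C)C(=O)OC | intermediate
30 | C11 alcohol, C1 acetate | OC[C@@H]1C(=C)CC[C@H]2[C@@]1(C)[C@@H](OC(C)=O)CC[C@@]2(C)C(=O)OC | intermediate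
31 | C11 iodide, C1 acetate | IC[C@@H]1C(=C)CC[C@H]2[C@@]1(C)[C@@H](OC(C)=O)CC[C@@]2(C)C(=O)OC | intermediate
32 | prop-2-yn-1-ol | C#CCO | starting material
33 | (E)-alkenyldimethylalane dimethylaluminium alkoxide | C[Al](C)/C=C(C)/CO[Al](C)C | intermediate
34 | (E)-3-iodo-2-methylprop-2-en-1-ol | OC/C(C)=C/I | intermediate
35 | (E)-3-iodo-2-methylprop-2-enal | O=C/C(C)=C/I | intermediate
36 | (E)-1-iodo-2-methylbuta-1,3-diene | C=C/C(C)=C/I | intermediate
37 | C11 alkylzinc iodide, C1 acetate | I[Zn]C[C@@H]1C(=C)CC[C@H]2[C@@]1(C)[C@@H](OC(C)=O)CC[C@@]2(C)C(=O)OC | intermediate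
38 | CNP0235031.1, methyl 1-acetoxylabda-8(17),12E,14-trien-19-oate (1S,4R,5S,9R,10S) | C=C/C(C)=C/C[C@@H]1C(=C)CC[C@H]2[C@@]1(C)[C@@H](OC(C)=O)CC[C@@]2(C)C(=O)OC | target

Total step count: 22. Longest linear sequence: 19 (steps 1–18 and 22). Steps 19–21 make the dienyl iodide in parallel.

Steps most likely to fail

1. Step 13.
- What may go wrong: a proton may pass from the acidic CH2 groups beside the C8 ketone to the C9 samarium enolate, or the crowded aldol addition may reverse, so that only ring A closes.
- Fallback (ring B closed in a separate anionic step, methylene added afterwards): it sets out from 19 and returns at 26.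
- DDQ cleavage of the 4-methoxybenzyl ether of 19 gives the hydroxy Weinreb amide F1, and Dess–Martin oxidation gives the aldehyde F2.
- SmI2 in THF/t-BuOH then closes only ring A and protonates the enolate, giving the monocyclic γ-hydroxy ester F3.
- After silylation (TESOTf, 2,6-lutidine) to the triethylsilyl ether F4, LiN(SiMe3)2 forms the C9 ester enolate. This acylates on the C8 Weinreb amide (Dieckmann-type closure) to give the decalin β-keto ester F5, whose C9 centre equilibrates to the equatorial ester.
- Non-basic methylenation (Zn, CH2Br2, TiCl4) gives the silylated methylene ester F6, and aqueous HF in MeCN removes the silyl group to reach 26.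

2. Step 10.
- What may go wrong: the Grignard reagent may also attack the C11 ester, and the β-ketosilane may slowly protodesilylate while it is carried through steps 11 and 12.
- Fallback (the ketone is unveiled only in the last oxidation): it sets out from 19 and returns at 23.
- Cp2Zr(H)Cl reduces the Weinreb amide of 19 chemoselectively to the C8 aldehyde F7.
- Reagent 20 adds to it at −78 °C, where no ester reacts, to give the β-hydroxysilane F8 (both C8 epimers serve).
- DDQ gives the diol F9, and Dess–Martin periodinane (2.5 equiv, NaHCO3) oxidises both alcohols at once to 23.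

3. Step 6.
- What may go wrong: addition to the crowded ketone may be slow, with loss of E/Z control and gradual epimerisation at C5 on prolonged heating with base.
- Fallback (stereospecific substitution instead of olefination): it sets out from 11 and returns at 14.
- Acid 11 is activated with CDI and homologated with potassium methyl malonate/MgCl2 to the β-keto ester F10.
- NaH and ClP(O)(OEt)2 trap its chelated enolate as the Z enol phosphate F11.
- Me2CuLi replaces the phosphate by methyl with retention to give 14.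

Further compounds
F1 | step 13 | hydroxy Weinreb amide (C1–OH, C8 amide, C4/C5 as in 19) | OCCC[C@@](C)(C(=O)OC)[C@@H](CCC(=O)N(C)OC)/C(C)=C/C(=O)OC
F2 | step 13 | C1 aldehyde with C8 Weinreb amide | O=CCC[C@@](C)(C(=O)OC)[C@@H](CCC(=O)N(C)OC)/C(C)=C/C(=O)OC
F3 | step 13 | monocyclic ring A γ-hydroxy ester (C1, C4, C5, C10 as in 25) | COC(=O)C[C@]1(C)[C@@H](O)CC[C@@](C)(C(=O)OC)[C@H]1CCC(=O)N(C)OC
F4 | step 13 | C1 triethylsilyl ether of F3 | COC(=O)C[C@]1(C)[C@@H](O[Si](CC)(CC)CC)CC[C@@](C)(C(=O)OC)[C@H]1CCC(=O)N(C)OC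
F5 | step 13 | trans-decalin C8 ketone C9 ester, C1 triethylsilyl ether | COC(=O)[C@@H]1C(=O)CC[C@H]2[C@@]1(C)[C@@H](O[Si](CC)(CC)CC)CC[C@@]2(C)C(=O)OC
F6 | step 13 | C1 triethylsilyl ether of 26 | COC(=O)[C@@H]1C(=C)CC[C@H]2[C@@]1(C)[C@@H](O[Si](CC)(CC)CC)CC[C@@]2(C)C(=O)OC
F7 | step 10 | C8 aldehyde, C1 4-methoxybenzyl ether | COc1ccc(COCCC[C@@](C)(C(=O)OC)[C@@H](CCC=O)/C(C)=C/C(=O)OC)cc1
F8 | step 10 | C8 β-hydroxysilane (C8 epimers), C1 4-methoxybenzyl ether | COc1ccc(COCCC[C@@](C)(C(=O)OC)[C@@H](CCC(O)C[Si](C)(C)C)/C(C)=C/C(=O)OC)cc1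
F9 | step 10 | C1,C8 diol (C8 epimers) | OCCC[C@@](C)(C(=O)OC)[C@@H](CCC(O)C[Si](C)(C)C)/C(C)=C/C(=O)OC
F10 | step 6 | C10 β-keto methyl ester from 11 | COc1ccc(COCCC[C@@](C)(/C=C/C)[C@@H](CCC=C)C(=O)CC(=O)OC)cc1
F11 | step 6 | (Z)-diethyl enol phosphate of F10 (phosphate cis to CO2Me) | COc1ccc(COCCC[C@@](C)(/C=C/C)[C@@H](CCC=C)/C(OP(=O)(OCC)OCC)=C/C(=O)OC)cc1
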